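The numbers in the tables are simulated for an exercise; scatter was added.

**One step.** In a one-step world, starting material and reagent simply give product, and the south-west charges allow 70.0 %. You have two runs to test that, and one question.

the same everywhere: starting material 0.10 M

| charge | reagent | protic impurity | free catalyst | remark | time |
|---|---|---|---|---|---|
| south-west | 0.070 M | 0.10 M | 0.91 mM | the very flask that is asked about, followed so far |  |
| north | 0.070 M | 0.10 M | 1.8 mM | run made earlier |  |
| flask | 0.0700 M | 0.100 M | 0.91 mM |  | 5.0 h |

south-west run (percent of the starting material charged)

| time / min | product / % | starting material / % |
|---|---|---|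
| 5.00 | 37.0 | 2.7 |
| 10.0 | 39.9 | 0 |
| 15.0 | 38.5 | 0.7 |
| 30.0 | 38.3 | 1.2 |
| 60.0 | 39.7 | 1.6 |

north run (percent of the starting material charged)

| time / h | product / % | starting material / % |
|---|---|---|
| 0.417 | 51.3 | 0 |
| 1.33 | 50.6 | 0.5 |
| 2.50 | 48.9 | 0 |
| 4.00 | 51.4 | 0 |
| 5.00 | 51.0 | 0 |

(each reading ± 1 percentage point)

- the reaction counts as stopped when no species that holds the starting material changes by six tenths of a point or more over the second half of the time

- which holds at 5.0 h: what has brought the reaction to rest, or that it has not come to rest (no working catalyst is left / the reagent has run out first / it is still moving / all of the starting material has reacted)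
- product at 5.0 h, in percent of the starting material charged

**Missing material.** South-west levels off from 10.0 min at a mean reading of 39.1 %, well below that ceiling. Its starting material reads 0 % at that moment. One-to-one, this product costs 55.9 % of the reagent, so reagent remains.

**First objection.** Dead catalyst flattens a curve too, but with no other path open, starting material then stays behind. The last south-west reading is 1.6 %, far short of the 60.9 % missing. So a side path took it, probably through the protic impurity.

**Split ratio.** By these readings, south-west loses 1.56 to that path per unit of product; call this the split ratio, a selectivity factor. North, at [free catalyst] = 1.8 mM, levels at 50.6 %, a split of 0.975. That reading is close to the crossing at 1, where the two paths take equal shares. South-west lies on the side path's part of it.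

**Second objection.** Perhaps the split simply goes inversely with [free catalyst]. That predicts 0.787 for north, which reads 0.975. So you shouldn't extrapolate in catalyst. Here you needn't, since the asked flask repeats south-west. North also stays flat, from 51.3 % to 51.0 % at 5.00 h. I commit to 39.1 % product, with the starting material reacted away, since its last south-west reading is 1.6 % with a scatter of 1 percentage point.

**The result.** The forecast says all of the starting material has reacted and 39.1 %: “The flask repeats south-west”. The flask gives all of the starting material has reacted and 38.9 %.

    starting material + free catalyst → catalyst intermediate A (k = 17.0 M⁻¹ s⁻¹)
    catalyst intermediate A → catalyst intermediate B (k = 0.430 s⁻¹)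
    reagent + catalyst intermediate B → catalyst intermediate C (k = 19.0 M⁻¹ s⁻¹)
    catalyst intermediate C → by-product + catalyst intermediate D (k = 47.0 s⁻¹)
    catalyst intermediate D → free catalyst + product (k = 1.70 s⁻¹)
    crystals ⇌ by-product, rate k6*(cs6 - [by-product]) while solid is left; crystals form when [by-product] > cs6 (solubility = 1.70 mM, k = 0.180 s⁻¹)
    starting material + protic impurity → quenched substrate (k = 0.110 M⁻¹ s⁻¹)

**Side step.** The run without the step from starting material and protic impurity to quenched substrate ends at 70.0 % product, not 38.9 %, so that step is the main reason for the shortfall. The flask holds 61.1 % quenched substrate at 5.00 h, a split of 1.57. Scale 1.56 by [protic impurity] for the neighbour charged with 0.17 M of protic impurity, its other charges held: its split should be 2.65, hence 27.4 % product, and it gives 25.1 %.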